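**Plan**
- Retrosynthesis: cut C3–CH2CO2Me (peroxycarbenium ion plus ketene acetal), then the side-chain alkene C5'=C6' (Julia–Kocienski), then C2'–C3' (cross-metathesis, then saturation), then C6–C1' (peroxycarbenium ion plus allylsilane), and last both ring C–O bonds, C3–O2 and C6–O1.
- Enabling feature: in the 1,2-dioxane the peroxide-bearing carbons C3 and C6 are bridged by C4–C5, so the ring is a cyclobutene (C3=C6, C4, C5) with O–O inserted across its double bond.
- Forward: but-1-ene → 3-ethylcyclobutanone → chiral enol triflate → (S)-1,3-diethylcyclobutene → ozonolysis in methanol closes the dioxane as a 3,6-dimethoxy bis-acetal → allyl at C6 → chain by cross-metathesis with a chiral sulfone, diimide, Julia–Kocienski → acetate at C3 last.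
- Stereochemistry: C4 from chiral lithium amide desymmetrisation of the cyclobutanone; C6 and C3 from axial attack on peroxycarbenium ions steered by the equatorial C4 ethyl; C4' from copper-catalysed asymmetric allylic alkylation; 5'E from the Julia–Kocienski step.

Key step: step 5

Assumption: the sense of induction of the chiral lithium amide (step 3) and of the phosphoramidite ligand (step 7) is assigned by analogy; should either give the opposite enantiomer, its equally available antipode is used.

Dioxane locants follow the target throughout (C3 acetal carbon, C4 CH(Et), C6 quaternary carbon); side-chain carbons are C1'–C8' counted from C6.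

**Step 1**
Reactants: 1 but-1-ene; 2 trichloroacetyl chloride
Product: 4 2,2-dichloro-3-ethylcyclobutan-1-one (racemic), via dichloroketene 3 (not isolated)
Conditions: Zn–Cu couple, POCl3, Et2O, excess but-1-ene condensed in, sealed vessel, 0 → 25 °C, sonication
Reagents that add atoms: trichloroacetyl chloride (2), ClC(=O)C(Cl)(Cl)Cl
Why: Zinc dechlorination of the acid chloride releases dichloroketene, which undergoes the usual thermal [2+2] ketene–alkene cycloaddition with a terminal alkene to place the alkyl-bearing carbon next to CCl2.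

**Step 2**
Reactants: 4 2,2-dichloro-3-ethylcyclobutan-1-one
Product: 5 3-ethylcyclobutan-1-one
Conditions: Zn dust, AcOH, 60 °C
Reagents that add atoms: none
Why: Reductive dehalogenation of α,α-dichloroketones by zinc in acetic acid is the standard follow-up to dichloroketene cycloadditions and leaves an achiral ketone with two enantiotopic α-methylene groups.

**Step 3**
Reactants: 5 3-ethylcyclobutan-1-one
Product: 7 (S)-3-ethylcyclobut-1-en-1-yl trifluoromethanesulfonate, via lithium (S)-3-ethylcyclobut-1-en-1-olate 6 (not isolated)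
Conditions: (R,R)-bis(1-phenylethyl)amine, n-BuLi, LiCl, THF, −100 °C; then N-(5-chloro-2-pyridyl)triflimide, −100 → −40 °C
Reagents that add atoms: N-(5-chloro-2-pyridyl)bis(trifluoromethanesulfonimide), Clc1ccc(N(S(=O)(=O)C(F)(F)F)S(=O)(=O)C(F)(F)F)nc1
Why: Enantioselective deprotonation with a C2-symmetric chiral lithium amide, established for 3-substituted cyclobutanones, removes a proton from one of the two enantiotopic CH2 groups so that C3 becomes a stereocentre (S), and fast O-triflation at low temperature fixes the enolate before proton exchange can erode it.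

**Step 4**
Reactants: 7 (S)-3-ethylcyclobut-1-en-1-yl trifluoromethanesulfonate; 8 ethylmagnesium bromide
Product: 9 (S)-1,3-diethylcyclobut-1-ene
Conditions: EtMgBr, Fe(acac)3 (5 mol%), THF/NMP, −30 °C; pentane extraction, volatile product carried on as a titrated CH2Cl2 solution
Reagents that add atoms: ethylmagnesium bromide (8), CC[Mg]Br
Why: Iron-catalysed Kumada-type coupling of alkenyl triflates with alkyl Grignard reagents is fast at low temperature, tolerates β-hydrogens on the ethyl group and does not touch the allylic stereocentre.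

**Step 5**
Reactants: 9 (S)-1,3-diethylcyclobut-1-ene
Product: 12 (4S)-4,6-diethyl-3,6-dimethoxy-1,2-dioxane (anomer mixture at C3/C6), via (2S)-2-ethyl-4-hydroperoxy-4-methoxyhexanal 10 (not isolated), via (4S)-4,6-diethyl-6-methoxy-1,2-dioxan-3-ol 11 (not isolated)
Conditions: O3, CH2Cl2/MeOH, −78 °C; N2 purge; then TsOH (cat.), MeOH, 0 °C, short; solid NaHCO3
Reagents that add atoms: ozone, [O-][O+]=O; methanol, CO
Why: Ozone adds to the strained trisubstituted ring alkene by 1,3-dipolar cycloaddition and the primary ozonide cycloreverts (Criegee mechanism), preferentially to a ketone oxide at the ethyl-bearing carbon and an aldehyde that remain tethered through C5–C4, and solvent methanol intercepts the carbonyl oxide as the α-methoxy hydroperoxide 10. The hydroperoxide then adds to the aldehyde in a 6-exo-trig closure that forms the second C–O bond and the 1,2-dioxane ring (11), and brief acid in methanol exchanges the hemiacetal hydroxyl for methoxy, which also funnels the minor, reversed cleavage mode to the same bis-acetal 12. The closest known reaction type is the ozonolysis of cycloalkenes in methanol with unsymmetrical work-up, where a short tether lets the methoxy hydroperoxide close onto the second carbonyl as a cyclic peroxy hemiacetal. No stereocentre has to be controlled: C3 and C6 arise as anomers that are erased in the later ionisations, and C4 is carried over unchanged from 9, the acid step being kept short and cold so that the open-chain α-branched aldehyde cannot enolise. The selectivity needed is chemoselectivity, methanol capture against ozonide or oligomer formation, secured by methanol in large excess as co-solvent and by the favourable six-membered closure driven by release of cyclobutene strain.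

**Step 6**
Reactants: 12 (4S)-4,6-diethyl-3,6-dimethoxy-1,2-dioxane; 13 allyltrimethylsilane
Product: 14 (4S,6S)-4,6-diethyl-3-methoxy-6-(prop-2-en-1-yl)-1,2-dioxane (C3 anomers)
Conditions: allyltrimethylsilane (1.5 equiv), SnCl4 (1.0 equiv), CH2Cl2, −78 °C
Reagents that add atoms: allyltrimethylsilane (13), C=CC[Si](C)(C)C
Why: In this Sakurai-type allylation the Lewis acid ionises the ketal methoxy group at C6 (tertiary peroxycarbenium ion) far more readily than the acetal at C3, and the allylsilane attacks axially on the half-chair with the C4 ethyl pseudo-equatorial, so the allyl group ends up trans to the C4 ethyl and the C6 ethyl equatorial (6S).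

**Step 7**
Reactants: 15 (E)-1,4-dibromobut-2-ene; 8 ethylmagnesium bromide
Product: 16 (R)-3-(bromomethyl)pent-1-ene
Conditions: EtMgBr (Et2O solution, slow addition), Cu(O2C-2-thienyl) (3 mol%), BINOL-derived bis(1-phenylethyl)amine phosphoramidite (3.3 mol%), CH2Cl2, −78 °C
Reagents that add atoms: ethylmagnesium bromide (8), CC[Mg]Br
Why: Copper-catalysed asymmetric allylic alkylation of E-allylic bromides with Grignard reagents proceeds by ligand-controlled SN2′ attack, the symmetric dibromide giving the same branched product from either end and the resulting homoallylic bromide being inert, so the ligand sets the C4' stereocentre (R).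

**Step 8**
Reactants: 16 (R)-3-(bromomethyl)pent-1-ene; 17 1-phenyl-1H-tetrazole-5-thiol
Product: 18 5-{[(2R)-2-ethylbut-3-en-1-yl]sulfanyl}-1-phenyl-1H-tetrazole
Conditions: K2CO3, DMF, 50 °C
Reagents that add atoms: 1-phenyl-1H-tetrazole-5-thiol (17), Sc1nnnn1-c1ccccc1
Why: The soft thiolate displaces the primary bromide by SN2 without touching the adjacent stereocentre or the terminal alkene.

**Step 9**
Reactants: 18 5-{[(2R)-2-ethylbut-3-en-1-yl]sulfanyl}-1-phenyl-1H-tetrazole
Product: 19 5-{[(2R)-2-ethylbut-3-en-1-yl]sulfonyl}-1-phenyl-1H-tetrazole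
Conditions: (NH4)6Mo7O24·4H2O (10 mol%), 30% aq H2O2, EtOH, 0 °C → rt
Reagents that add atoms: hydrogen peroxide, OO
Why: Molybdate-catalysed peroxide oxidation takes sulfides to sulfones and does not epoxidise an unactivated terminal alkene, the usual preparation of Julia–Kocienski sulfones.

**Step 10**
Reactants: 14 (4S,6S)-4,6-diethyl-3-methoxy-6-(prop-2-en-1-yl)-1,2-dioxane; 19 5-{[(2R)-2-ethylbut-3-en-1-yl]sulfonyl}-1-phenyl-1H-tetrazole
Product: 20 5-{[(2R)-2-ethyl-5-[(4S,6S)-4,6-diethyl-3-methoxy-1,2-dioxan-6-yl]pent-3-en-1-yl]sulfonyl}-1-phenyl-1H-tetrazole (E/Z mixture, C3 anomers)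
Conditions: second-generation Grubbs catalyst RuCl2(=CHPh)(PCy3)(H2IMes) (5 mol%), 19 in excess, CH2Cl2, 40 °C
Reagents that add atoms: 5-{[(2R)-2-ethylbut-3-en-1-yl]sulfonyl}-1-phenyl-1H-tetrazole (19), O=S(=O)(C[C@H](CC)C=C)c1nnnn1-c1ccccc1
Why: In this olefin cross-metathesis both terminal alkenes are slow to homodimerise (one neopentyl-like, one allylically branched), so the cross product is favoured with 19 in excess, the ruthenium carbene tolerates dialkyl peroxides and sulfones, and alkene geometry is irrelevant because the bond is saturated next.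

**Step 11**
Reactants: 20 the cross-metathesis product
Product: 21 5-{[(2R)-2-ethyl-5-[(4S,6S)-4,6-diethyl-3-methoxy-1,2-dioxan-6-yl]pentyl]sulfonyl}-1-phenyl-1H-tetrazole (C3 anomers)
Conditions: dipotassium azodicarboxylate, AcOH, CH2Cl2/MeOH, 0 °C → rt, repeated charges
Reagents that add atoms: none
Why: Diimide reduction transfers hydrogen to the C=C bond by a concerted syn addition and, unlike catalytic hydrogenation, leaves the O–O bond, the peroxyacetal and the sulfone intact.

**Step 12**
Reactants: 21 the saturated sulfone; 22 propanal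
Product: 23 (4S,6S)-4,6-diethyl-6-[(4R,5E)-4-ethyloct-5-en-1-yl]-3-methoxy-1,2-dioxane (C3 anomers)
Conditions: KN(SiMe3)2 (1.05 equiv), DME, −60 °C; then propanal, −60 °C → rt
Reagents that add atoms: propanal (22), CCC=O
Why: In the Julia–Kocienski olefination the potassium anion of the 1-phenyltetrazolyl sulfone adds to the aldehyde and Smiles rearrangement with loss of SO2 should favour the E-alkene in DME, while the C4' centre β to sulfur is not acidic and the hindered base is consumed by the sulfone at low temperature before it can attack the peroxide.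

**Step 13**
Reactants: 23 (4S,6S)-4,6-diethyl-6-[(4R,5E)-4-ethyloct-5-en-1-yl]-3-methoxy-1,2-dioxane; 24 1-(tert-butyldimethylsilyloxy)-1-methoxyethene
Product: 25 methyl 2-{(3S,4S,6S)-4,6-diethyl-6-[(4R,5E)-4-ethyloct-5-en-1-yl]-1,2-dioxan-3-yl}acetate (target)
Conditions: TiCl4 (1.1 equiv), CH2Cl2, −78 °C
Reagents that add atoms: 1-(tert-butyldimethylsilyloxy)-1-methoxyethene (24), C=C(OC)O[Si](C)(C)C(C)(C)C
Why: In this Mukaiyama-type addition the Lewis acid ionises the only remaining acetal (C3) to a secondary peroxycarbenium ion whose half-chair is locked by the cis-1,3 ethyl groups at C4 and C6 both being equatorial, and axial attack of the silyl ketene acetal then places CH2CO2Me cis to the C4 ethyl (3S).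

**Compound list**
1 | but-1-ene | C=CCC | starting material
2 | trichloroacetyl chloride | ClC(=O)C(Cl)(Cl)Cl | starting material
3 | dichloroketene (formed in situ) | O=C=C(Cl)Cl | intermediate
4 | 2,2-dichloro-3-ethylcyclobutan-1-one (racemic) | CCC1CC(=O)C1(Cl)Cl | intermediate
5 | 3-ethylcyclobutan-1-one | CCC1CC(=O)C1 | intermediate
6 | lithium (S)-3-ethylcyclobut-1-en-1-olate (formed in situ) | [Li]OC1=C[C@@H](CC)C1 | intermediate
7 | (S)-3-ethylcyclobut-1-en-1-yl trifluoromethanesulfonate | O=S(=O)(OC1=C[C@@H](CC)C1)C(F)(F)F | intermediate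
8 | ethylmagnesium bromide | CC[Mg]Br | starting material
9 | (S)-1,3-diethylcyclobut-1-ene | CCC1=C[C@@H](CC)C1 | intermediate
10 | (2S)-2-ethyl-4-hydroperoxy-4-methoxyhexanal (formed in situ, C4 epimers) | CCC(OC)(OO)C[C@H](CC)C=O | intermediate
11 | (4S)-4,6-diethyl-6-methoxy-1,2-dioxan-3-ol (formed in situ, anomers) | CCC1(OC)C[C@H](CC)C(O)OO1 | intermediate
12 | (4S)-4,6-diethyl-3,6-dimethoxy-1,2-dioxane (anomers at C3 and C6) | CCC1(OC)C[C@H](CC)C(OC)OO1 | intermediate
13 | allyltrimethylsilane | C=CC[Si](C)(C)C | starting material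
14 | (4S,6S)-4,6-diethyl-3-methoxy-6-(prop-2-en-1-yl)-1,2-dioxane (C3 anomers) | C=CC[C@@]1(CC)C[C@H](CC)C(OC)OO1 | intermediate
15 | (E)-1,4-dibromobut-2-ene | BrC/C=C/CBr | starting material
16 | (R)-3-(bromomethyl)pent-1-ene | BrC[C@H](CC)C=C | intermediate
17 | 1-phenyl-1H-tetrazole-5-thiol | Sc1nnnn1-c1ccccc1 | starting material
18 | 5-{[(2R)-2-ethylbut-3-en-1-yl]sulfanyl}-1-phenyl-1H-tetrazole | C=C[C@@H](CC)CSc1nnnn1-c1ccccc1 | intermediate
19 | 5-{[(2R)-2-ethylbut-3-en-1-yl]sulfonyl}-1-phenyl-1H-tetrazole | O=S(=O)(C[C@H](CC)C=C)c1nnnn1-c1ccccc1 | intermediate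
20 | 5-{[(2R)-2-ethyl-5-[(4S,6S)-4,6-diethyl-3-methoxy-1,2-dioxan-6-yl]pent-3-en-1-yl]sulfonyl}-1-phenyl-1H-tetrazole (E/Z, C3 anomers) | O=S(=O)(C[C@H](CC)C=CC[C@@]1(CC)C[C@H](CC)C(OC)OO1)c1nnnn1-c1ccccc1 | intermediate
21 | 5-{[(2R)-2-ethyl-5-[(4S,6S)-4,6-diethyl-3-methoxy-1,2-dioxan-6-yl]pentyl]sulfonyl}-1-phenyl-1H-tetrazole (C3 anomers) | O=S(=O)(C[C@H](CC)CCC[C@@]1(CC)C[C@H](CC)C(OC)OO1)c1nnnn1-c1ccccc1 | intermediate
22 | propanal | CCC=O | starting material
23 | (4S,6S)-4,6-diethyl-6-[(4R,5E)-4-ethyloct-5-en-1-yl]-3-methoxy-1,2-dioxane (C3 anomers) | CC/C=C/[C@H](CC)CCC[C@@]1(CC)C[C@H](CC)C(OC)OO1 | intermediate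
24 | 1-(tert-butyldimethylsilyloxy)-1-methoxyethene | C=C(OC)O[Si](C)(C)C(C)(C)C | starting material
25 | methyl 2-{(3S,4S,6S)-4,6-diethyl-6-[(4R,5E)-4-ethyloct-5-en-1-yl]-1,2-dioxan-3-yl}acetate | CC/C=C/[C@H](CC)CCC[C@@]1(CC)C[C@H](CC)[C@H](CC(=O)OC)OO1 | target

**Step count**
Total: 13 steps. Longest linear sequence: 10 steps (steps 1–6 and 10–13, from but-1-ene); the sulfone 19 is made in a 3-step branch (steps 7–9).

**Steps most likely to fail**

Step 5. Recombination of the carbonyl oxide with the tethered carbonyl (ozonide or oligomeric peroxides) may outrun methanol capture, and the acid exchange may enolise the open-chain aldehyde or expel hydrogen peroxide. The fallback sets out from 9 and separates alkene cleavage from peroxide installation. Ozonolysis in CH2Cl2 with dimethyl sulfide reduction would give (2S)-2-ethyl-4-oxohexanal F1, used at once because its α-centre is labile. Addition of ethereal hydrogen peroxide, the known condensation of 1,4-dicarbonyl compounds, would give (4S)-4,6-diethyl-1,2-dioxane-3,6-diol F2. Catalytic TsOH in methanol at 0 °C would then exchange both hydroxyls and return to the route at 12.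

Step 6. Ionisation at the C3 acetal may compete with that at the C6 ketal, giving misplaced or double allylation. The fallback sets out from 11, isolated by omitting the acid treatment of step 5, and differentiates the two centres by a protecting group instead of by intrinsic reactivity. Silylation with tert-butyldimethylsilyl triflate and 2,6-lutidine would give (4S)-3-[(tert-butyldimethylsilyl)oxy]-4,6-diethyl-6-methoxy-1,2-dioxane F3, in which only C6 carries a small, Lewis-basic leaving group. Allylation with 13 and SnCl4 would give (4S,6S)-3-[(tert-butyldimethylsilyl)oxy]-4,6-diethyl-6-(prop-2-en-1-yl)-1,2-dioxane F4. Acidic methanol would swap the silyloxy group for methoxy and rejoin the route at 14.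

Step 13. Lewis-acid-triggered heterolysis of the O–O bond may compete with the slower ionisation of the secondary acetal, and facial selectivity next to the C4 ethyl may be incomplete. The fallback sets out from 23 and avoids Lewis acids by forming the C3–O bond last instead of the C3–C bond.
- Mild aqueous acid would hydrolyse the acetal to (4S,6S)-4,6-diethyl-6-[(4R,5E)-4-ethyloct-5-en-1-yl]-1,2-dioxan-3-ol F5, the ring tautomer of a hydroperoxy aldehyde.
- Wittig olefination of the open form with methyl (triphenylphosphoranylidene)acetate would give methyl (2E,4S,6S,10R,11E)-4,6,10-triethyl-6-hydroperoxytetradeca-2,11-dienoate F6.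
- Diethylamine in trifluoroethanol would bring about the known 6-exo conjugate addition of the hydroperoxide to the enoate, arriving at the target 25 together with its C3 epimer, methyl 2-{(3R,4S,6S)-4,6-diethyl-6-[(4R,5E)-4-ethyloct-5-en-1-yl]-1,2-dioxan-3-yl}acetate F7, to be removed by chromatography.

**Further compounds**
F1 | step 5 | (2S)-2-ethyl-4-oxohexanal | CCC(=O)C[C@H](CC)C=O
F2 | step 5 | (4S)-4,6-diethyl-1,2-dioxane-3,6-diol | CCC1(O)C[C@H](CC)C(O)OO1
F3 | step 6 | (4S)-3-[(tert-butyldimethylsilyl)oxy]-4,6-diethyl-6-methoxy-1,2-dioxane | CCC1(OC)C[C@H](CC)C(O[Si](C)(C)C(C)(C)C)OO1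
F4 | step 6 | (4S,6S)-3-[(tert-butyldimethylsilyl)oxy]-4,6-diethyl-6-(prop-2-en-1-yl)-1,2-dioxane | C=CC[C@@]1(CC)C[C@H](CC)C(O[Si](C)(C)C(C)(C)C)OO1
F5 | step 13 | (4S,6S)-4,6-diethyl-6-[(4R,5E)-4-ethyloct-5-en-1-yl]-1,2-dioxan-3-ol | CC/C=C/[C@H](CC)CCC[C@@]1(CC)C[C@H](CC)C(O)OO1
F6 | step 13 | methyl (2E,4S,6S,10R,11E)-4,6,10-triethyl-6-hydroperoxytetradeca-2,11-dienoate | CC/C=C/[C@H](CC)CCC[C@@](OO)(CC)C[C@H](CC)/C=C/C(=O)OC
F7 | step 13 | methyl 2-{(3R,4S,6S)-4,6-diethyl-6-[(4R,5E)-4-ethyloct-5-en-1-yl]-1,2-dioxan-3-yl}acetate | CC/C=C/[C@H](CC)CCC[C@@]1(CC)C[C@H](CC)[C@@H](CC(=O)OC)OO1
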